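- What stood in the flask at 10 d, and which change added most?

- the product and idle adduct together standing at 10 d, as a percentage of the substrate charged
- the change that raises the amount of product and idle adduct together at 10 d, in percent of the substrate charged most ("none" if none brings more than 2 percentage points) (south / east / none)
- amount of product and idle adduct together at 10 d, in percent of the substrate charged, after east

| flask | substrate | reagent in the second phase | remark | time | volume of the second phase over the first |
|---|---|---|---|---|---|
| zeta | 0.23 M | 1.1 equiv | run made earlier |  |  |
| eta | 0.34 M | 1.1 equiv | run made earlier |  |  |
| flask | 0.45 M | 1.10 equiv |  | 10 d | 2.0 |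

- zeta (time / d: product / %, idle adduct / %): 0.833: 1, 1; 1.67: 13, 0; 3.00: 19, 0; 5.00: 32, 0; 10.0: 43, 0
- eta (time / d: product / %, idle adduct / %): 0.833: 8, 0; 1.67: 12, 0; 3.00: 22, 3; 5.00: 27, 0; 10.0: 44, 0

(each reading ± 2 percentage points)

- product is meant together with its idle adduct
- in the second phase: reagent in the second phase; everything else is in the first
- charges count per volume of the first phase; a concentration in a rate is the amount of a species over the volume of its own phase; every rate counts per litre of the first phase
- the earlier runs hold the two phases in the same ratio of volumes as the flask asked about

- south: doubling the amount of reagent in the second phase, all else as stated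
- east: doubling the transfer coefficient of the reagent in the second phase, all else as stated

- I started with the earlier runs. Going from [substrate] = 0.23 M in zeta to 0.34 M in eta raised the charge by a factor of 1.48, yet the product readings at 10.0 d stood at 43% and 44%.
- So I judged the rate-limiting step to be first order, with a time that did not follow the charge.
- Next I replaced each curve by the mean of the two runs. That mean was 29.5% at 5.00 d and 43.5% at 10.0 d.
- The second stretch added 14 percentage points, less than the first, so the curve bent.
- The bend time, the time in which the gap between the curve and its plateau shrinks by a factor of e, read 6.71 d. The plateau read 56.1%. Both carry the scatter of the readings.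
- The next rung was the run itself. The 10 d spanned 1.49 bend times, so I expected the flask on the bend, at 43.5%.
- I took east to cut the bend time to half at the same plateau, which gave 53.3%. I took south to raise the starting pace as well and to add reagent, so I ranked it first.
- The forecast gave 44% (40% to 48%), south, and 62% (51% to 73%) after east, above my figure, holding that “percent conversion is independent of concentration”.
- The flask gave 42.4%. South added 14 points, more than the 8.8 points of east, and east reached 51.2%.

    substrate + reagent in the reaction phase → product (k = 1.40 × 10⁻⁴ M⁻¹ s⁻¹)
    reagent in the reaction phase + product ⇌ idle adduct, settled at all times (K = 1.60 M⁻¹)
    reagent in the reaction phase ⇌ reagent in the second phase, rate k3*([reagent in the reaction phase] - [reagent in the second phase]/K3) per volume of the first phase (partition coefficient = 2.80, kL = 7.60 × 10⁻⁶ s⁻¹)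
    2 substrate → homo dimer (k = 6.90 × 10⁻⁶ M⁻¹ s⁻¹)

- In the flask, 98% of the homo dimer turnover up to 10 d stood by 5.00 d, while substrate fell to 12.8%. Reagent kept crossing into the reaction phase and forming product, with half of the crossing done by 2.85 d and half of the product step done by 2.76 d. The bend time had given 53.3% for east, against 51.2%.
- For the same flask read at 2.5 d, the bend time and plateau gave 17.4%. The computed reading was 19.6%.

The earlier runs and the new flask were computed with constants of no real substance.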